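The readings stem from a simulated flask with constants of no real substance.

If you repeat these flasks, watch one ratio: cX/cZ.

| flask | X | L | remark | time |
|---|---|---|---|---|
| north-west | 0.050 M | 0.075 M | run made earlier |  |
| south-east | 0.034 M | 0.075 M | run made earlier |  |
| south | 0.075 M | 0.075 M | run made earlier |  |
| gamma | 0.050 M | 0.0750 M | everything together at the start | 1.0 h |
| delta | 0.050 M (fed, over 50 min) | 0.0750 M | all else is in the flask from the start; the feed brings no volume worth counting | 1.0 h |
| eta | 0.050 M | 0.0750 M (fed, over 50 min) | all else is in the flask from the start; the feed brings no volume worth counting | 1.0 h |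

| run | time / min | Z / % | X / % |
|---|---|---|---|
| north-west | 3.00 | 15 | 82 |
| north-west | 10.0 | 31 | 47 |
| north-west | 15.0 | 29 | 33 |
| north-west | 25.0 | 25 | 15 |
| north-west | 40.0 | 10 | 6 |
| north-west | 50.0 | 6 | 2 |
| north-west | 60.0 | 4 | 1 |
| south-east | 5.00 | 25 | 67 |
| south-east | 10.0 | 31 | 46 |
| south-east | 15.0 | 29 | 30 |
| south-east | 20.0 | 30 | 22 |
| south-east | 25.0 | 22 | 16 |
| south-east | 30.0 | 19 | 10 |
| south-east | 40.0 | 13 | 4 |
| south | 2.00 | 12 | 86 |
| south | 6.00 | 25 | 64 |
| south | 10.0 | 29 | 48 |
| south | 15.0 | 32 | 31 |
| south | 20.0 | 28 | 20 |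
| south | 30.0 | 19 | 8 |
| south | 40.0 | 12 | 5 |

(readings scatter by 2 percentage points)

- the earlier runs were read with a standard deviation of 2 percentage points

* the flask with the highest amount of Z, in percent of the X charged ("all alike" if they lie within 1.5 percentage points) (gamma / delta / eta / all alike)
* final Z, as a percentage of the X charged, in gamma
* final Z, as a percentage of the X charged, in delta
* final Z, as a percentage of the X charged, in eta

1. X at 10.0 min reads 47 %, 46 % and 48 % in the earlier runs, across different X charges. So X falls first order. From north-west, 15 % at 25.0 min gives kx = 0.0759 min⁻¹.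
2. Z stops rising when making equals use. North-west loses Z from 25.0 min to 50.0 min. Add back the making, kx times the mean X, and divide by the mean Z, and you read a use constant kz = 0.0906 min⁻¹. That gives the turning ratio, r = kz/kx = 1.19, the cX/cZ at which Z stops rising with L charged at 0.075 M and L still in the flask. It is a reading, with scatter 2 points on each number. Above r, with L still in the flask, Z climbs. Below r, Z falls.
3. Setting one, everything together. Gamma repeats north-west, whose last reading gives 0.250, under r. So expect Z falling, near 4 %.
4. Setting two, feed X. Each portion of X decays for its own age, so by hand delta keeps 12.1 % of X at 1.0 h, more than north-west's 1 %. So delta is still making Z at the end.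
5. Setting three, feed L. Every earlier run held L at 0.075 M, so r says nothing about eta. I give no number for it.
6. The forecast names delta, with 3 % for gamma, 16 % for delta and 8 % for eta. Its gamma stands below my reading. On eta it says: “Eta is poorly determined, since every run used the same L.”
7. The flasks give delta as highest, with 6.24 % in gamma, 17.2 % in delta and 7.70 % in eta.

    D ⇌ Q (K = 0.0340, k = 115 min⁻¹)
    L + Q → E (k = 49100 M⁻¹ min⁻¹)
    X ⇌ D (K = 0.0596, k = 0.0768 min⁻¹)
    L + D → Z (k = 25200 M⁻¹ min⁻¹)
    Z ⇌ J (K = 23.0, k = 0.0960 min⁻¹)
    D → G (k = 0.0110 min⁻¹)

At the end, cX/cZ is 0.687 in delta and 0.161 in gamma, both under r. Delta leads gamma by 11 points, and the loss of Z to J, both ways, is the largest single effect on that lead. With that step taken away, the lead becomes −10 points. In one more flask, gamma's recipe with 0.20 M of X, the ratio reads 35.4 with L at 0 %, so r does not apply there, and Z stands at 1.61 %.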